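**Plan**

- The six-membered ring of the target is a dearomatised acylphloroglucinol. Its only sp3 ring carbon, C5 (benzofuran numbering), lies between the C4 and C6 carbonyls and carries both prenyl groups. The retrosynthesis therefore first cuts both C5–CH2 bonds, giving an aromatic dihydrobenzofuran diphenol whose single free ring CH is C5.
- Further cuts: the O1–C2 bond of the dihydrofuran (phenol oxygen onto an epoxide), the epoxide back to a prenyl alkene, the aryl–CH2 bond (C-prenylation) and the aryl–acyl bond, ending at phloroglucinol, isobutyryl chloride and prenyl bromide.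
- Forward: the benzene ring is bought, then acylated and mono-C-prenylated. The dihydrofuran ring closes by 5-exo epoxide opening. The carbocycle is never built; it is only dearomatised in the last step by geminal diprenylation.
- Position of the furan oxygen: a TIPS ether on the hydroxyl para to the acyl group leaves only the hydroxyl between acyl group and side chain within reach of the epoxide. Both ortho hydroxyls are masked as acetates during the epoxidation so that no free phenol meets the oxidant.
- Stereochemistry: the single stereocentre (C2, S) comes from a Shi epoxidation with the D-fructose-derived ketone, which gives the (R)-epoxide. It is inverted once in the SN2 ring closure and is not touched afterwards.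

Key step: step 8

Assumption: the target is an enolised β-triketone and the SMILES shows one tautomer (exocyclic enol hydrogen-bonded to the C6 carbonyl); the route delivers the compound as its tautomeric equilibrium mixture.

**Route**

Step 1
Reactants: 1 phloroglucinol; 2 isobutyryl chloride
Product: 3 2-methyl-1-(2,4,6-trihydroxyphenyl)propan-1-one (phlorisobutyrophenone)
Conditions: AlCl3 (4 equiv), PhNO2, rt → 65 °C; then ice/aq. HCl
Reagents that add atoms: none
Why: Friedel–Crafts acylation of the very electron-rich triol occurs at carbon, and the chelated, deactivated aryl ketone–AlCl3 complex resists a second acylation.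

Step 2
Reactants: 3 phlorisobutyrophenone; 4 prenyl bromide
Product: 5 2-methyl-1-[2,4,6-trihydroxy-3-(3-methylbut-2-en-1-yl)phenyl]propan-1-one
Conditions: 4 (1.0 equiv), 10% aq. KOH, 0 °C; then aq. HCl
Reagents that add atoms: none
Why: C-alkylation of an ambident phloroglucinol phenoxide (SN2 on the primary allylic bromide) is favoured in water, where the oxyanions are hydrogen-bonded, and because 3 has two equivalent free ring carbons a limiting amount of bromide should give a single mono-prenyl regioisomer.

Step 3
Reactants: 5 mono-prenyl acylphloroglucinol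
Product: 6 1-[2,6-dihydroxy-3-(3-methylbut-2-en-1-yl)-4-(triisopropylsilyloxy)phenyl]-2-methylpropan-1-one (TIPS on the hydroxyl para to the acyl group)
Conditions: TIPSCl (1.05 equiv), imidazole, DMF, 0 °C
Reagents that add atoms: triisopropylsilyl chloride, CC(C)[Si](Cl)(C(C)C)C(C)C
Why: Silyl ether formation should occur selectively at the hydroxyl para to the ketone, which is the most acidic and the only one not locked in a hydrogen bond to the carbonyl, while the bulky TIPS group is slow to attack the chelated ortho hydroxyls.

Step 4
Reactants: 6 para-O-TIPS diphenol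
Product: 7 2-(2-methylpropanoyl)-4-(3-methylbut-2-en-1-yl)-5-(triisopropylsilyloxy)-1,3-phenylene diacetate
Conditions: Ac2O, pyridine, DMAP (cat.), CH2Cl2, 0 °C → rt
Reagents that add atoms: acetic anhydride, CC(=O)OC(C)=O
Why: DMAP-catalysed O-acylation (nucleophilic acyl-transfer catalysis) caps both chelated phenols, which makes the ring electron-poor and inert to the dioxirane of the next step and provides esters that are removed by mild methanolysis when the ring is to be closed.

Step 5
Reactants: 7 diacetate alkene
Product: 8 4-{[(2R)-3,3-dimethyloxiran-2-yl]methyl}-2-(2-methylpropanoyl)-5-(triisopropylsilyloxy)-1,3-phenylene diacetate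
Conditions: D-fructose-derived Shi ketone (0.3 equiv), KHSO5 (as 2KHSO5·KHSO4·K2SO4), K2CO3, Bu4NHSO4 (cat.), MeCN–CH2(OMe)2–aq. Na2B4O7 buffer (pH 10.5), −10 → 0 °C
Reagents that add atoms: potassium peroxymonosulfate, [K+].[O-]S(=O)(=O)OO
Why: Shi asymmetric epoxidation: the chiral dioxirane generated from the D-fructose-derived ketone transfers oxygen to the trisubstituted alkene through a spiro transition state from the face that gives the (R)-epoxide, so the sole stereocentre is set under reagent control while the fully O-protected arene is left alone.

Step 6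
Reactants: 8 (R)-epoxide diacetate
Product: 10 1-[(2S)-6-hydroxy-2-(2-hydroxypropan-2-yl)-4-(triisopropylsilyloxy)-2,3-dihydro-1-benzofuran-7-yl]-2-methylpropan-1-one, via free bis-phenol epoxide 9 (not isolated)
Conditions: K2CO3, MeOH, 0 °C → rt; then aq. NH4Cl
Reagents that add atoms: none
Why: Methanolysis of the two aryl acetates (transesterification) frees the phenoxide next to the side chain, which opens the epoxide at its secondary carbon in a 5-exo-tet SN2 reaction with inversion, turning the (R)-epoxide into the (S)-configured dihydrobenzofuran and the epoxide oxygen into the tertiary alcohol; the silylated para oxygen cannot compete and the other free phenol cannot reach.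

Step 7
Reactants: 10 TIPS-protected dihydrobenzofuran
Product: 11 1-[(2S)-4,6-dihydroxy-2-(2-hydroxypropan-2-yl)-2,3-dihydro-1-benzofuran-7-yl]-2-methylpropan-1-one
Conditions: Bu4NF, AcOH, THF, 0 °C
Reagents that add atoms: none
Why: Fluoride-induced cleavage of the aryl silyl ether (desilylation) is driven by the Si–F bond and is buffered with acetic acid so that the electron-rich diphenol is not kept as an air-sensitive phenoxide; the stereocentre and the tertiary alcohol are not involved.

Step 8
Reactants: 11 (S)-dihydrobenzofuran diphenol; 4 prenyl bromide (two equivalents enter the product)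
Product: 13 garcinielliptone HD [(2S,7Z)-7-(1-hydroxy-2-methylpropylidene)-2-(2-hydroxypropan-2-yl)-5,5-bis(3-methylbut-2-en-1-yl)-2,3-dihydro-1-benzofuran-4,6(5H,7H)-dione], via C5-monoprenyl diphenol 12 (not isolated)
Conditions: 4 (2.3 equiv), 10% aq. KOH, 0 °C → rt; then aq. HCl
Reagents that add atoms: none
Why: In aqueous KOH the diphenol 11 is ionised and its only unsubstituted ring carbon C5, ortho to both oxyanions, attacks the primary carbon of prenyl bromide (SN2) to give 12 after tautomerisation; 12 is deprotonated again and alkylated a second time at the same carbon, which then bears no hydrogen, so the ring cannot rearomatise and rests as the enolised β-triketone 13. The closest known reaction is the lupulone-type alkylative dearomatisation of acylphloroglucinols by geminal C-prenylation with prenyl bromide and aqueous or alkoxide base. No ring is closed and no stereocentre is formed; C2 is remote from any acidic site, so its (S) configuration is carried through unchanged. The step needs C- over O-alkylation, SN2 over SN2′ attack and C5 over C3a attack: water hydrogen-bonds the oxyanions and leaves the soft carbon as the nucleophile, the primary allylic bromide reacts at its unhindered terminus, and C5 is flanked by two oxyanions whereas C3a has only one and already bears the furan CH2. Over-alkylation should be limited because 13 is a vinylogous acid whose delocalised anion is a poor nucleophile, and the tertiary alcohol is not ionised under these conditions.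

**Compound list**

1 | phloroglucinol (benzene-1,3,5-triol) | Oc1cc(O)cc(O)c1 | starting material
2 | isobutyryl chloride | CC(C)C(Cl)=O | starting material
3 | 2-methyl-1-(2,4,6-trihydroxyphenyl)propan-1-one | CC(C)C(=O)c1c(O)cc(O)cc1O | intermediate
4 | prenyl bromide (1-bromo-3-methylbut-2-ene) | CC(C)=CCBr | starting material
5 | 2-methyl-1-[2,4,6-trihydroxy-3-(3-methylbut-2-en-1-yl)phenyl]propan-1-one | CC(C)C(=O)c1c(O)cc(O)c(CC=C(C)C)c1O | intermediate
6 | 1-[2,6-dihydroxy-3-(3-methylbut-2-en-1-yl)-4-(triisopropylsilyloxy)phenyl]-2-methylpropan-1-one | CC(C)C(=O)c1c(O)cc(O[Si](C(C)C)(C(C)C)C(C)C)c(CC=C(C)C)c1O | intermediate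
7 | 2-(2-methylpropanoyl)-4-(3-methylbut-2-en-1-yl)-5-(triisopropylsilyloxy)-1,3-phenylene diacetate | CC(C)C(=O)c1c(OC(C)=O)cc(O[Si](C(C)C)(C(C)C)C(C)C)c(CC=C(C)C)c1OC(C)=O | intermediate
8 | 4-{[(2R)-3,3-dimethyloxiran-2-yl]methyl}-2-(2-methylpropanoyl)-5-(triisopropylsilyloxy)-1,3-phenylene diacetate | CC(C)C(=O)c1c(OC(C)=O)cc(O[Si](C(C)C)(C(C)C)C(C)C)c(C[C@H]2OC2(C)C)c1OC(C)=O | intermediate
9 | 1-[3-{[(2R)-3,3-dimethyloxiran-2-yl]methyl}-2,6-dihydroxy-4-(triisopropylsilyloxy)phenyl]-2-methylpropan-1-one (phenoxide in the flask, not isolated) | CC(C)C(=O)c1c(O)cc(O[Si](C(C)C)(C(C)C)C(C)C)c(C[C@H]2OC2(C)C)c1O | intermediate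
10 | 1-[(2S)-6-hydroxy-2-(2-hydroxypropan-2-yl)-4-(triisopropylsilyloxy)-2,3-dihydro-1-benzofuran-7-yl]-2-methylpropan-1-one | O1[C@H](C(C)(C)O)Cc2c(O[Si](C(C)C)(C(C)C)C(C)C)cc(O)c(C(=O)C(C)C)c12 | intermediate
11 | 1-[(2S)-4,6-dihydroxy-2-(2-hydroxypropan-2-yl)-2,3-dihydro-1-benzofuran-7-yl]-2-methylpropan-1-one | O1[C@H](C(C)(C)O)Cc2c(O)cc(O)c(C(=O)C(C)C)c12 | intermediate
12 | 1-[(2S)-4,6-dihydroxy-2-(2-hydroxypropan-2-yl)-5-(3-methylbut-2-en-1-yl)-2,3-dihydro-1-benzofuran-7-yl]-2-methylpropan-1-one (not isolated) | O1[C@H](C(C)(C)O)Cc2c(O)c(CC=C(C)C)c(O)c(C(=O)C(C)C)c12 | intermediate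
13 | garcinielliptone HD | CC(C)=CCC1(CC=C(C)C)C(=O)C2=C(O[C@H](C(C)(C)O)C2)/C(=C(/O)C(C)C)C1=O | target

**Step count**

Total: 8 steps. Longest linear sequence: 8 steps (1 → 3 → 5 → 6 → 7 → 8 → 10 → 11 → 13).

**Steps most likely to fail**

Step 8. The double alkylation may be diverted by O-prenylation, by attack at C3a, by further alkylation of the product anion, or by hydrolysis of the bromide before the second C–C bond forms. Fallback: setting out from 11, both prenyl groups would be delivered as a π-prenyl palladium complex, using Pd(PPh3)4 (zerovalent palladium, catalytic) and prenyl methyl carbonate (COC(=O)OCC=C(C)C, 2.2 equiv) in THF at room temperature. This is a Tsuji–Trost allylation: the methoxide released on ionisation deprotonates the phenol, the soft C5 nucleophile attacks the unsubstituted terminus of the π-prenyl ligand, and any O-prenyl ether re-ionises and is funnelled to carbon. The sequence again passes through 12 and rejoins the route at 13; it makes no compound outside the list (F0).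

Step 5. The aryl acetates may hydrolyse in the pH 10.5 medium before the alkene has reacted, exposing an electron-rich phenoxide to the oxidant, and facial discrimination next to the crowded arene may be insufficient. Fallback: setting out from 7, epoxidation under anhydrous, non-basic conditions (mCPBA, NaHCO3, CH2Cl2, 0 °C) would give racemic 4-[(3,3-dimethyloxiran-2-yl)methyl]-2-(2-methylpropanoyl)-5-(triisopropylsilyloxy)-1,3-phenylene diacetate F1. Treatment with K2CO3 in MeOH as in step 6 would pass through the racemic free bis-phenol epoxide F2 (not isolated) to racemic 1-[6-hydroxy-2-(2-hydroxypropan-2-yl)-4-(triisopropylsilyloxy)-2,3-dihydro-1-benzofuran-7-yl]-2-methylpropan-1-one F3. Its enantiomers would be separated by preparative chromatography on a chiral stationary phase, and the (S)-enantiomer is 10, where the route is rejoined. The stereocentre then comes from a resolution instead of catalyst control, at the cost of half the material.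

Step 2. Over-alkylation to di- and triprenylated and dearomatised products, together with O-alkylation, may leave little of the mono-C-prenyl compound. Fallback: setting out from 3, the para hydroxyl would be etherified with 3-chloro-3-methylbut-1-yne (K2CO3, KI, CuI cat., acetone) to 1-[2,6-dihydroxy-4-(2-methylbut-3-yn-2-yloxy)phenyl]-2-methylpropan-1-one F4. Semi-hydrogenation (H2, Pd on CaCO3 poisoned with Pb(OAc)2, quinoline, EtOAc) would give 1-[2,6-dihydroxy-4-(2-methylbut-3-en-2-yloxy)phenyl]-2-methylpropan-1-one F5. Heating F5 in toluene triggers an aromatic Claisen rearrangement that delivers exactly one prenyl group to the ortho carbon and re-forms the phenol, rejoining the route at 5.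

**Further compounds**

F0 | step 8 | none | none
F1 | step 5 | racemic 4-[(3,3-dimethyloxiran-2-yl)methyl]-2-(2-methylpropanoyl)-5-(triisopropylsilyloxy)-1,3-phenylene diacetate | CC(C)C(=O)c1c(OC(C)=O)cc(O[Si](C(C)C)(C(C)C)C(C)C)c(CC2OC2(C)C)c1OC(C)=O
F2 | step 5 | racemic 1-[3-[(3,3-dimethyloxiran-2-yl)methyl]-2,6-dihydroxy-4-(triisopropylsilyloxy)phenyl]-2-methylpropan-1-one (not isolated) | CC(C)C(=O)c1c(O)cc(O[Si](C(C)C)(C(C)C)C(C)C)c(CC2OC2(C)C)c1O
F3 | step 5 | racemic 1-[6-hydroxy-2-(2-hydroxypropan-2-yl)-4-(triisopropylsilyloxy)-2,3-dihydro-1-benzofuran-7-yl]-2-methylpropan-1-one | O1C(C(C)(C)O)Cc2c(O[Si](C(C)C)(C(C)C)C(C)C)cc(O)c(C(=O)C(C)C)c12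
F4 | step 2 | 1-[2,6-dihydroxy-4-(2-methylbut-3-yn-2-yloxy)phenyl]-2-methylpropan-1-one | CC(C)C(=O)c1c(O)cc(OC(C)(C)C#C)cc1O
F5 | step 2 | 1-[2,6-dihydroxy-4-(2-methylbut-3-en-2-yloxy)phenyl]-2-methylpropan-1-one | CC(C)C(=O)c1c(O)cc(OC(C)(C)C=C)cc1O
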